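**Assumptions:** The target (5-hydroxy-6,7,8,4'-tetramethoxyflavone, 5-O-desmethyltangeretin) has no stereocentres or stereogenic axes, so "single enantiomer" needs no stereocontrol. I also assume a de novo construction is wanted, so the commercial natural product tangeretin is not used as a starting material.

## Retrosynthetic overview
1. Target ⇐ tangeretin (7) by chelation-controlled cleavage of the 5-OMe peri to the C4 carbonyl.
2. The pyranone C-ring is the only ring formed, and it is formed last, by I2/DMSO oxidative cyclisation of a 2'-hydroxychalcone (6); the A and B rings are purchased arenes.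
3. Chalcone 6 ⇐ Claisen–Schmidt condensation of 2-hydroxy-3,4,5,6-tetramethoxyacetophenone (4) with 4-methoxybenzaldehyde (5).
4. Acetophenone 4 ⇐ 3,4,5-trimethoxyphenol (1) by ortho-acetylation, bromination of the single remaining Ar–H, and Cu-mediated Br→OMe exchange.

## Route

**Step 1**
Reactants: 1, 3,4,5-trimethoxyphenol
Product: 2, 1-(6-hydroxy-2,3,4-trimethoxyphenyl)ethan-1-one
Conditions: AcOH, BF3·OEt2 (3 equiv), 85–90 °C, 2 h; then H2O/MeOH to hydrolyse the BF2 chelate
Reagents that add atoms: acetic acid, CC(=O)O
Why: Friedel–Crafts acylation (O-acylation/Fries pathway) of a highly activated phenol; the two open positions are equivalent and ortho to OH, so one regioisomer forms, and moderate temperature and short time avoid BF3 cleavage of the ortho-OMe.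

**Step 2**
Reactants: 2, 1-(6-hydroxy-2,3,4-trimethoxyphenyl)ethan-1-one
Product: 3, 1-(3-bromo-2-hydroxy-4,5,6-trimethoxyphenyl)ethan-1-one
Conditions: NBS (1.05 equiv), MeCN, 0 °C → rt, dark
Reagents that add atoms: N-bromosuccinimide, O=C1CCC(=O)N1Br
Why: Electrophilic aromatic bromination at the only remaining Ar–H (ortho to OH, flanked by OMe); the ring is far more reactive than the ketone α-position under non-radical, non-acidic conditions.

**Step 3**
Reactants: 3, 1-(3-bromo-2-hydroxy-4,5,6-trimethoxyphenyl)ethan-1-one
Product: 4, 1-(2-hydroxy-3,4,5,6-tetramethoxyphenyl)ethan-1-one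
Conditions: NaOMe (28% in MeOH, 10 equiv), CuBr (0.5 equiv), DMF, 110 °C, N2; then 1 M HCl
Reagents that add atoms: sodium methoxide, [Na+].[O-]C
Why: Ullmann-type Cu(I)-mediated methoxylation of an aryl bromide ortho to a phenoxide (the 5-bromovanillin → syringaldehyde type of reaction); the hindered ketone and the methyl ethers are inert to NaOMe.

**Step 4**
Reactants: 4, 1-(2-hydroxy-3,4,5,6-tetramethoxyphenyl)ethan-1-one; 5, 4-methoxybenzaldehyde (1.2 equiv)
Product: 6, (E)-1-(2-hydroxy-3,4,5,6-tetramethoxyphenyl)-3-(4-methoxyphenyl)prop-2-en-1-one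
Conditions: KOH (50% aq, 10 equiv), EtOH, rt, 24–48 h; then HCl to pH 3
Reagents that add atoms: none (both partners are numbered reactants; water is lost)
Why: Claisen–Schmidt (crossed aldol) condensation with a non-enolisable aldehyde; E1cB dehydration gives the thermodynamic (E)-enone, whose geometry is erased in the next step.

**Step 5**
Reactants: 6, the (E)-2'-hydroxychalcone
Product: 7, 5,6,7,8-tetramethoxy-2-(4-methoxyphenyl)-4H-chromen-4-one (tangeretin)
Conditions: I2 (10 mol%), DMSO, 130 °C, 2–4 h; aq. Na2S2O3 work-up
Reagents that add atoms: none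
Why: I2/DMSO oxidative cyclisation: 6-endo oxa-Michael closure of the single free 2'-OH, then iodination/HI elimination with DMSO regenerating I2; only one phenol is free, so only the 5,6,7,8-pattern can form.

**Step 6**
Reactants: 7, tangeretin
Product: 8, 5-hydroxy-6,7,8-trimethoxy-2-(4-methoxyphenyl)-4H-chromen-4-one (target)
Conditions: BCl3 (1 M in CH2Cl2, 1.3 equiv), CH2Cl2, −78 → 0 °C, 1 h; then MeOH / 1 M HCl
Reagents that add atoms: none (CH3 is removed as MeCl)
Why: Chelation-directed Lewis-acid O-demethylation: boron bound to C4=O delivers chloride only to the peri 5-OMe through a six-membered chelate, and limiting equivalents and temperature leave the 6-, 7-, 8- and 4'-OMe intact.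

## Compound list
1 | 3,4,5-trimethoxyphenol | COc1cc(O)cc(OC)c1OC | starting material
2 | 1-(6-hydroxy-2,3,4-trimethoxyphenyl)ethan-1-one | CC(=O)c1c(O)cc(OC)c(OC)c1OC | intermediate
3 | 1-(3-bromo-2-hydroxy-4,5,6-trimethoxyphenyl)ethan-1-one | CC(=O)c1c(O)c(Br)c(OC)c(OC)c1OC | intermediate
4 | 1-(2-hydroxy-3,4,5,6-tetramethoxyphenyl)ethan-1-one | CC(=O)c1c(O)c(OC)c(OC)c(OC)c1OC | intermediate
5 | 4-methoxybenzaldehyde (p-anisaldehyde) | COc1ccc(C=O)cc1 | starting material
6 | (E)-1-(2-hydroxy-3,4,5,6-tetramethoxyphenyl)-3-(4-methoxyphenyl)prop-2-en-1-one | COc1ccc(/C=C/C(=O)c2c(O)c(OC)c(OC)c(OC)c2OC)cc1 | intermediate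
7 | 5,6,7,8-tetramethoxy-2-(4-methoxyphenyl)-4H-chromen-4-one (tangeretin) | COc1ccc(-c2cc(=O)c3c(OC)c(OC)c(OC)c(OC)c3o2)cc1 | intermediate
8 | 5-hydroxy-6,7,8-trimethoxy-2-(4-methoxyphenyl)-4H-chromen-4-one (achiral) | COc1ccc(-c2cc(=O)c3c(O)c(OC)c(OC)c(OC)c3o2)cc1 | target

## Summary
Total steps: 6. Longest linear sequence: 6 (1 → 2 → 3 → 4 → 6 → 7 → 8; aldehyde 5 is purchased).

Steps most likely to fail, with fallbacks:

1. **Step 3 (Cu-mediated methoxylation).** The bromide is di-ortho-substituted and next to a phenoxide, so hydrodebromination back to 2 or stalling is possible. Fallback: drop halide displacement and install the fifth oxygen by formylation/Dakin chemistry. This runs 1,2,3,5-tetramethoxybenzene → Vilsmeier aldehyde → Baeyer–Villiger/hydrolysis to 2,3,4,6-tetramethoxyphenol → O-methylation to pentamethoxybenzene → AcCl/AlCl3 acylation with concomitant ortho-demethylation, giving 4 directly.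

2. **Step 6 (selective 5-O-demethylation).** Excess reagent or warming can also cleave the 6-OMe. Fallback: move the demethylation to the acetophenone stage. Chelation-controlled cleavage of 4 gives the C2-symmetric 2,6-dihydroxy-3,4,5-trimethoxyacetophenone; condensation with 5 and I2/DMSO oxidation then give 8 directly, since cyclisation through either OH gives the same flavone.

3. **Step 4 (Claisen–Schmidt on a di-ortho-substituted, electron-rich acetophenone).** The reaction may be slow or give chalcone/flavanone mixtures. Fallback: replace steps 4–5 with a Baker–Venkataraman sequence. O-acylate 4 with 4-methoxybenzoyl chloride, rearrange with base (KOH/pyridine or LiHMDS) to the 1,3-diketone, and cyclodehydrate with H2SO4/AcOH to 7.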